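**Strategy.** Ring C is cut at C3–C4 and O1–C2. Because C3 carries a methoxy group and sits next to C4, the C2–C3 unit with ring B maps onto an ω-methoxyacetophenone, while C4 with ring A maps onto a salicylaldehyde whose two ortho hydroxyls, the future O1 and 5-OH, are interchangeable. One acid-mediated operation joins the fragments by aldol condensation and closes the pyrylium ring, delivering a 3-methoxyflavylium salt with all ring A and ring B oxygens in place. The precursors are the mirror-symmetric 4-benzyloxy-2,6-dihydroxy-3,5-dimethoxybenzaldehyde and 2-methoxy-1-(2,4,5-trimethoxyphenyl)ethanone. C4 is afterwards raised to the ketone through the flavylium pseudobase, and hydrogenolysis frees the 7-hydroxyl.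

Key step: step 6

Assumption: the aryl bromide and the Weinreb amide used in step 5 are taken as catalogue chemicals; the two non-isolated intermediates that carry a stereocentre are racemic, which is without consequence because the target is achiral.

**Step 1**
Reactants: 1 2,6-dimethoxyphenol
Product: 2 2-(benzyloxy)-1,3-dimethoxybenzene
Conditions: BnBr, K2CO3, DMF, 60 °C
Reagents that add atoms: benzyl bromide BrCc1ccccc1
Why: Williamson ether synthesis, in which the phenoxide of 1 is alkylated by the reactive benzylic bromide to give a 1,2,3-trialkoxybenzene whose central oxygen is twisted out of conjugation, which later steers substitution away from the position para to it.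

**Step 2**
Reactants: 2 2-(benzyloxy)-1,3-dimethoxybenzene
Product: 3 3-(benzyloxy)-1,5-dibromo-2,4-dimethoxybenzene
Conditions: NBS (2.1 equiv), MeCN, 0 °C to rt, dark
Reagents that add atoms: N-bromosuccinimide O=C1CCC(=O)N1Br
Why: Electrophilic aromatic bromination, in which each bromine should enter ortho to one flanking methoxy group and para to the other, so that both carbons next to the methoxy groups are filled and the carbon para to the benzyloxy group stays free.

**Step 3**
Reactants: 3 3-(benzyloxy)-1,5-dibromo-2,4-dimethoxybenzene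
Product: 4 5-(benzyloxy)-4,6-dimethoxybenzene-1,3-diol
Conditions: Pd2(dba)3 (2 mol %), tBuXPhos (8 mol %), KOH (6 equiv), degassed 1,4-dioxane/H2O, 100 °C; then aq. HCl, 0 °C, under Ar
Reagents that add atoms: potassium hydroxide [K+].[OH-]
Why: Palladium-catalysed hydroxylation of aryl bromides (Buchwald–Hartwig-type C–O coupling), in which the bulky biaryl phosphine lets zerovalent palladium insert into the electron-rich C–Br bonds and promotes C–O reductive elimination, while benzyl and methyl ethers are inert to hot hydroxide when air is excluded.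

**Step 4**
Reactants: 4 5-(benzyloxy)-4,6-dimethoxybenzene-1,3-diol
Product: 6 4-(benzyloxy)-2,6-dihydroxy-3,5-dimethoxybenzaldehyde, via aryl iminium chloride 5 (not isolated)
Conditions: POCl3, DMF, MeCN, 0 °C to rt; then H2O, 50 °C
Reagents that add atoms: N,N-dimethylformamide CN(C)C=O; water O
Why: Vilsmeier–Haack formylation, in which the chloroiminium ion attacks the only unsubstituted ring carbon, activated by two ortho hydroxyls and the para benzyloxy group, and hydrolysis of iminium salt 5 releases the doubly hydrogen-bonded aldehyde.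

**Step 5**
Reactants: 7 1-bromo-2,4,5-trimethoxybenzene; 8 N,2-dimethoxy-N-methylacetamide
Product: 11 2-methoxy-1-(2,4,5-trimethoxyphenyl)ethan-1-one, via aryllithium 9 (not isolated), via lithium hemiaminalate 10 (not isolated)
Conditions: n-BuLi, THF, −78 °C; then 8, −78 to 0 °C; aq. HCl (1 M)
Reagents that add atoms: none
Why: Bromine–lithium exchange followed by Weinreb ketone synthesis, in which the chelated tetrahedral adduct 10 resists a second addition and collapses to the ketone only on acidic quench, the site of the carbonyl being fixed by the bromine.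

**Step 6**
Reactants: 6 4-(benzyloxy)-2,6-dihydroxy-3,5-dimethoxybenzaldehyde; 11 2-methoxy-1-(2,4,5-trimethoxyphenyl)ethan-1-one
Product: 13 7-(benzyloxy)-5-hydroxy-3,6,8-trimethoxy-2-(2,4,5-trimethoxyphenyl)chromenylium chloride, via retrochalcone 12 (not isolated)
Conditions: dry HCl (g), EtOAc, 0 °C; sealed, 4 °C, 48 h; Et2O
Reagents that add atoms: hydrogen chloride Cl
Why: Hydrogen chloride enolises 11 toward its only α-carbon, the methoxy-bearing methylene, the enol adds to the protonated aldehyde of 6, and loss of water gives retrochalcone 12, which forms the C3–C4 bond. One of the two phenols ortho to the side chain then attacks the protonated ketone in a 6-exo-trig closure that forms the O1–C2 bond, and a second dehydration aromatises ring C to the pyrylium cation, which should precipitate as its chloride and so be withdrawn from further reaction. The closest known reaction type is the classical acid-catalysed condensation of ortho-hydroxybenzaldehydes with ω-methoxyacetophenones to 3-methoxyflavylium salts. No stereocentre is created, and the geometry of 12 does not matter because acid interconverts the isomers and only the E isomer, with the aryl group cis to the aroyl group, can cyclise. The selectivity needed is constitutional and the substrates secure it: the ketone has a single enolisable carbon and the two ortho hydroxyls of 6 are equivalent by symmetry, so either closure gives the same 5-hydroxy-7-benzyloxy salt. The benzyl ether should survive because the reaction is run at 0–5 °C in an ester solvent and the product leaves solution.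

**Step 7**
Reactants: 13 7-(benzyloxy)-5-hydroxy-3,6,8-trimethoxy-2-(2,4,5-trimethoxyphenyl)chromenylium chloride
Product: 16 7-(benzyloxy)-5-hydroxy-3,6,8-trimethoxy-2-(2,4,5-trimethoxyphenyl)-4H-chromen-4-one, via quinonoid anhydrobase 14 (not isolated), via C4 carbinol pseudobase 15 (not isolated)
Conditions: NaOAc (1.5 equiv), H2O (10 equiv), MeCN/CH2Cl2, rt; then activated MnO2 (15 equiv), rt, dark
Reagents that add atoms: water O
Why: Decker-type oxidation of a heteroaromatic cation through its pseudobase, a reaction type known with MnO2 for pyrylium and flavylium salts unsubstituted at the γ-carbon, in which acetate liberates the neutral quinonoid base 14 (an ortho-quinone methide whose methide carbon is C4), water adds there to give the doubly activated carbinol 15, and MnO2 dehydrogenates it, while the competing C2 adduct has no carbinol hydrogen and returns through the cation and the product is shielded by the hydrogen bond between 5-OH and the new C4 carbonyl.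

**Step 8**
Reactants: 16 7-(benzyloxy)-5-hydroxy-3,6,8-trimethoxy-2-(2,4,5-trimethoxyphenyl)-4H-chromen-4-one
Product: 17 5,7-dihydroxy-3,6,8-trimethoxy-2-(2,4,5-trimethoxyphenyl)-4H-chromen-4-one
Conditions: H2 (1 atm), Pd/C (10 wt %), EtOAc/MeOH, rt
Reagents that add atoms: none
Why: Hydrogenolysis of a benzyl aryl ether over palladium on carbon, which should cleave the benzylic C–O bond while the tetrasubstituted C2=C3 bond of the chromone, the methyl ethers and the carbonyl group stay untouched.

**Compound list**
1 | 2,6-dimethoxyphenol | COc1cccc(OC)c1O | starting material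
2 | 2-(benzyloxy)-1,3-dimethoxybenzene | COc1cccc(OC)c1OCc1ccccc1 | intermediate
3 | 3-(benzyloxy)-1,5-dibromo-2,4-dimethoxybenzene | COc1c(Br)cc(Br)c(OC)c1OCc1ccccc1 | intermediate
4 | 5-(benzyloxy)-4,6-dimethoxybenzene-1,3-diol | COc1c(O)cc(O)c(OC)c1OCc1ccccc1 | intermediate
5 | N-{[4-(benzyloxy)-2,6-dihydroxy-3,5-dimethoxyphenyl]methylidene}-N-methylmethanaminium chloride (not isolated) | C[N+](C)=Cc1c(O)c(OC)c(OCc2ccccc2)c(OC)c1O.[Cl-] | intermediate
6 | 4-(benzyloxy)-2,6-dihydroxy-3,5-dimethoxybenzaldehyde | O=Cc1c(O)c(OC)c(OCc2ccccc2)c(OC)c1O | intermediate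
7 | 1-bromo-2,4,5-trimethoxybenzene | COc1cc(OC)c(Br)cc1OC | starting material
8 | N,2-dimethoxy-N-methylacetamide | COCC(=O)N(C)OC | starting material
9 | (2,4,5-trimethoxyphenyl)lithium (not isolated) | [Li]c1cc(OC)c(OC)cc1OC | intermediate
10 | lithium 2-methoxy-1-[methoxy(methyl)amino]-1-(2,4,5-trimethoxyphenyl)ethan-1-olate, racemic (not isolated) | COCC([O-])(N(C)OC)c1cc(OC)c(OC)cc1OC.[Li+] | intermediate
11 | 2-methoxy-1-(2,4,5-trimethoxyphenyl)ethan-1-one | COCC(=O)c1cc(OC)c(OC)cc1OC | intermediate
12 | (E)-3-[4-(benzyloxy)-2,6-dihydroxy-3,5-dimethoxyphenyl]-2-methoxy-1-(2,4,5-trimethoxyphenyl)prop-2-en-1-one, aryl cis to aroyl (not isolated) | CO/C(=C/c1c(O)c(OC)c(OCc2ccccc2)c(OC)c1O)C(=O)c1cc(OC)c(OC)cc1OC | intermediate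
13 | 7-(benzyloxy)-5-hydroxy-3,6,8-trimethoxy-2-(2,4,5-trimethoxyphenyl)chromenylium chloride | COc1cc(OC)c(-c2[o+]c3c(OC)c(OCc4ccccc4)c(OC)c(O)c3cc2OC)cc1OC.[Cl-] | intermediate
14 | 7-(benzyloxy)-3,6,8-trimethoxy-2-(2,4,5-trimethoxyphenyl)-5H-chromen-5-one, quinonoid anhydrobase (not isolated) | COC1=C(c2cc(OC)c(OC)cc2OC)OC2=C(OC)C(OCc3ccccc3)=C(OC)C(=O)C2=C1 | intermediate
15 | 7-(benzyloxy)-3,6,8-trimethoxy-2-(2,4,5-trimethoxyphenyl)-4H-chromene-4,5-diol, racemic at C4 (not isolated) | COC1=C(c2cc(OC)c(OC)cc2OC)Oc2c(OC)c(OCc3ccccc3)c(OC)c(O)c2C1O | intermediate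
16 | 7-(benzyloxy)-5-hydroxy-3,6,8-trimethoxy-2-(2,4,5-trimethoxyphenyl)-4H-chromen-4-one | COc1cc(OC)c(-c2oc3c(OC)c(OCc4ccccc4)c(OC)c(O)c3c(=O)c2OC)cc1OC | intermediate
17 | 5,7-dihydroxy-3,6,8-trimethoxy-2-(2,4,5-trimethoxyphenyl)-4H-chromen-4-one (5,7-dihydroxy-3,6,8,2',4',5'-hexamethoxyflavone) | COc1cc(OC)c(-c2oc3c(OC)c(O)c(OC)c(O)c3c(=O)c2OC)cc1OC | target

**Step count**
Total: 8 steps. Longest linear sequence: 7 steps (steps 1, 2, 3, 4, 6, 7, 8); step 5 is the one-step side branch.

**Steps most likely to fail**

Step 7. Hydration may occur mainly at C2, and the hemiketal may open to the chalcone faster than the C4 carbinol is dehydrogenated. The electron-rich ring A phenol may also be oxidised on the MnO2 surface. The fallback lowers the oxidation level first and then oxidises a C–H bond instead of a pseudobase. Setting out from 13, NaBH4 in THF/MeCN at 0 °C should deliver hydride to C4 of the quinonoid base, as in the known borohydride reduction of flavylium salts to 4H-flavenes, giving 7-(benzyloxy)-3,6,8-trimethoxy-2-(2,4,5-trimethoxyphenyl)-4H-chromen-5-ol F1. Acetylation (Ac2O, pyridine) would mask the para-methoxyphenol as 7-(benzyloxy)-3,6,8-trimethoxy-2-(2,4,5-trimethoxyphenyl)-4H-chromen-5-yl acetate F2. Allylic/benzylic oxidation of the doubly activated C4 methylene with t-BuOOH and catalytic Rh2(cap)4 (dirhodium tetracaprolactamate) should then give 7-(benzyloxy)-3,6,8-trimethoxy-4-oxo-2-(2,4,5-trimethoxyphenyl)-4H-chromen-5-yl acetate F3. Methanolysis (K2CO3, MeOH, rt) removes the acetate and the route is rejoined at 16.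

Step 6. The benzyl ether may be cleaved by hydrogen chloride during the long exposure, or the condensation may stall because the doubly hydrogen-bonded aldehyde is a weak electrophile. The fallback forms the same two bonds in two separate stages, the first under base. Setting out from 6, both phenols are protected (MOMCl, iPr2NEt, CH2Cl2) to give 4-(benzyloxy)-3,5-dimethoxy-2,6-bis(methoxymethoxy)benzaldehyde F4. Claisen–Schmidt condensation of F4 with 11 (KOH, EtOH, rt) should give (Z)-3-[4-(benzyloxy)-3,5-dimethoxy-2,6-bis(methoxymethoxy)phenyl]-2-methoxy-1-(2,4,5-trimethoxyphenyl)prop-2-en-1-one F5. A short treatment with methanolic HCl at rt removes both acetals, isomerises the double bond and closes the pyrylium ring, so the route is rejoined at 13.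

Step 3. The second C–O coupling may stall on the electron-rich bromophenoxide, hydrodebromination or diaryl ether formation may compete, and the dianion of the product may be oxidised by traces of air in hot base. The fallback replaces C–O coupling by C–B bond formation and oxidation. Setting out from 3, double Miyaura borylation (B2pin2, Pd(dppf)Cl2, KOAc, 1,4-dioxane, 90 °C) should give 2,2'-[5-(benzyloxy)-4,6-dimethoxy-1,3-phenylene]bis(4,4,5,5-tetramethyl-1,3,2-dioxaborolane) F6. Oxidation of both C–B bonds (H2O2, aq. NaOH, THF, 0 °C), with acidification under argon, rejoins the route at 4.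

**Further compounds**
F1 | step 7 | 7-(benzyloxy)-3,6,8-trimethoxy-2-(2,4,5-trimethoxyphenyl)-4H-chromen-5-ol | COC1=C(c2cc(OC)c(OC)cc2OC)Oc2c(OC)c(OCc3ccccc3)c(OC)c(O)c2C1
F2 | step 7 | 7-(benzyloxy)-3,6,8-trimethoxy-2-(2,4,5-trimethoxyphenyl)-4H-chromen-5-yl acetate | COC1=C(c2cc(OC)c(OC)cc2OC)Oc2c(OC)c(OCc3ccccc3)c(OC)c(OC(C)=O)c2C1
F3 | step 7 | 7-(benzyloxy)-3,6,8-trimethoxy-4-oxo-2-(2,4,5-trimethoxyphenyl)-4H-chromen-5-yl acetate | COc1cc(OC)c(-c2oc3c(OC)c(OCc4ccccc4)c(OC)c(OC(C)=O)c3c(=O)c2OC)cc1OC
F4 | step 6 | 4-(benzyloxy)-3,5-dimethoxy-2,6-bis(methoxymethoxy)benzaldehyde | O=Cc1c(OCOC)c(OC)c(OCc2ccccc2)c(OC)c1OCOC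
F5 | step 6 | (Z)-3-[4-(benzyloxy)-3,5-dimethoxy-2,6-bis(methoxymethoxy)phenyl]-2-methoxy-1-(2,4,5-trimethoxyphenyl)prop-2-en-1-one | CO/C(=C\c1c(OCOC)c(OC)c(OCc2ccccc2)c(OC)c1OCOC)C(=O)c1cc(OC)c(OC)cc1OC
F6 | step 3 | 2,2'-[5-(benzyloxy)-4,6-dimethoxy-1,3-phenylene]bis(4,4,5,5-tetramethyl-1,3,2-dioxaborolane) | COc1c(B2OC(C)(C)C(C)(C)O2)cc(B2OC(C)(C)C(C)(C)O2)c(OC)c1OCc1ccccc1
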